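The data stem from a simulated flask for an exercise; noise was put on by code.

Early on, oak and larch both read 33.6% of the complex with one exchanged at 0.417 min, so I watched the tail instead.

| flask | starting complex | incoming ligand | remark | time |
|---|---|---|---|---|
| oak | 0.25 mM | 1.5 mM | run made earlier |  |
| larch | 0.38 mM | 1.5 mM | run made earlier |  |
| maple | 0.50 mM | 0.75 mM | run made earlier |  |
| flask | 0.50 mM | 1.50 mM |  | 6.0 min |

| run | time / min | complex with one exchanged / % | complex with three exchanged / % |
|---|---|---|---|
| oak | 0.417 | 33.6 | 15.4 |
| oak | 0.667 | 25.2 | 24.5 |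
| oak | 1.33 | 12.0 | 27.1 |
| oak | 2.50 | 4.5 | 18.0 |
| oak | 5.00 | 1.5 | 4.7 |
| larch | 0.417 | 33.6 | 12.8 |
| larch | 0.667 | 23.4 | 19.1 |
| larch | 1.33 | 13.1 | 17.7 |
| larch | 2.50 | 7.8 | 9.6 |
| larch | 5.00 | 5.7 | 1.8 |
| maple | 1.00 | 22.6 | 7.2 |
| maple | 2.00 | 16.4 | 1.8 |
| maple | 3.00 | 11.1 | 2.1 |
| maple | 4.00 | 10.4 | 1.4 |
| maple | 5.00 | 7.1 | 0 |

(each reading ± 1 percentage point)

- what was read earlier has a scatter of 1 percentage point, one standard deviation

* equivalents of incoming ligand to starting complex, everything else as given, that leave most complex with one exchanged at 6.0 min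
* the amount of complex with one exchanged then, in percent of the starting complex charged
* the amount of complex with one exchanged with the amounts as given

By 5.00 min the runs had parted: oak held 1.5%, larch 5.7%, and maple, the leanest in ligand at 1.50 equivalents, held 7.1%. So I put the best charge at or below maple's.

But the flask, at 3.00 equivalents, stood nearer larch's 3.95, so I took its tail from larch. Larch fell from 13.1% at 1.33 min to 5.7% at 5.00 min, which reads as 3.06 min. That is the tail half-life, the time in which the complex with one exchanged halves once past its peak; it treats the fall as pseudo-first-order, though ligand was being used meanwhile.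

From larch's reading at 1.33 min, the flask's 6.0 min lay 1.53 half-lives on, so my own estimate for the flask, borrowed from larch, was 4.54%.

The forecast gave 6.3% for the flask and 6.8% at 2.8 equiv, saying “The optimum looks broad”. My figure was lower, and my best charge leaner.

The flask gave 2.91%, and the best charge was 0.327 equiv, below both maple's and the forecast's, holding 10.0%.

    starting complex + incoming ligand ⇌ leaving ligand + complex with one exchanged (K = 0.390, k = 50.0 L mol⁻¹ s⁻¹)
    complex with one exchanged + incoming ligand ⇌ leaving ligand + complex with two exchanged (K = 1.90, k = 31.0 L mol⁻¹ s⁻¹)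
    complex with two exchanged + incoming ligand ⇌ leaving ligand + complex with three exchanged (K = 1.60, k = 120 L mol⁻¹ s⁻¹)
    complex with two exchanged → side product (k = 0.0750 s⁻¹)

At that best charge, 82.5% of the starting complex still stood in the flask. The same flask stopped at 2.5 min held 8.15%. My tail half-life of 3.06 min counts that forward 1.14 half-lives to 3.69%, and the flask at 6.0 min held 2.91%.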